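**Plan**

1. Numbering follows the target SMILES: C1 methyl, C2, C3=C4, C5 carbinol, C6=C7(Cl), C8, C9, O10, C11 carbonyl, C12=C13, C14, C15, C16–C18, spiro C19, C20–C22, C23, N24, C25; ring A = C19–C23, ring B = N24/C15–C19, ring C = N24/C25/C12–C15.
2. Cuts: O10–C11 (lactone), C3=C4 (back to an alkyne) and C4–C5, C12=C13 and N24–C25 (ring C), C14–C15, then C18–C19 (ring B) and C19–N24; what remains is a 2-substituted cyclopentanone from cyclopentanone and (E)-1-nitropropene.
3. Forward: ring A is bought; the ketone becomes a C19=C20 enecarbamate carrying an N-tethered 2-sulfonyl alkene; ring B closes by hydrogen-atom-transfer radical cyclisation; ring C by ring-closing metathesis; the C4–C9 chain is joined by alkynylation and the macrocycle closed by lactonisation, then alkyne semi-hydrogenation.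
4. Enabling feature: C19 is the fully substituted α-amino carbon shared by rings A and B and sits next to C23 with its CH(CH3)CH2O branch, so a flat α-carbamoyl radical centred on C19 is shielded on one face and C18 should bond from the other, which puts N24 on the side of the branch.
5. Stereochemistry: C23 and C2 from the organocatalyst (syn Michael adduct), C19 from C23 in the key step, C15 by hydride delivery to a cyclic imine, C5 by catalyst-controlled alkynylation, the C6=C7 geometry from a lactone ring, the cis C3=C4 olefin from semi-hydrogenation.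

Key step: step 9

Remark: the target is taken exactly as drawn, with C3=C4 cis and, across C6=C7, C5 cis to C8 and trans to Cl.
Remark: deprotonated, metalated and transient activated forms of a numbered compound (enolates, amide salts, alkynylzinc species, the mixed anhydride of step 24) are treated as that compound and carry no number.
Remark: the facial sense of the alkynylation in step 22 is assigned by analogy with aryl and alkenyl aldehydes; the mirror-image ligand is equally available if aldehyde 36 responds in the opposite sense.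

**Route**

Step 1
Reactants: 1 cyclopentanone; 2 (E)-1-nitroprop-1-ene
Product: 3 (2R)-2-[(2R)-1-nitropropan-2-yl]cyclopentan-1-one
Conditions: 1 (10 equiv, neat), 1-[3,5-bis(trifluoromethyl)phenyl]-3-[(2R)-pyrrolidin-2-ylmethyl]thiourea (10 mol%), n-PrCO2H (10 mol%), 0 °C
Reagents that add atoms: none
Why: Enamine-catalysed asymmetric Michael addition, in which the (R)-pyrrolidine forms the enamine of 1 and the thiourea holds the nitro group so that the nitroalkene is attacked through a synclinal transition state, should give the syn adduct with C23 (R) and C2 (R); the ketone is used in excess to suppress double addition.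

Step 2
Reactants: 3 (2R)-2-[(2R)-1-nitropropan-2-yl]cyclopentan-1-one
Product: 5 (2R)-2-[(2R)-1-hydroxypropan-2-yl]cyclopentan-1-one, via keto aldehyde 4 (not isolated)
Conditions: NaOMe (1.0 equiv), MeOH, 0 °C; O3, CH2Cl2/MeOH, −78 °C; N2 purge; NaBH4, −78 °C; aq. NH4Cl
Reagents that add atoms: ozone, [O-][O+]=O
Why: Nef reaction in its ozonolytic form (only the far more acidic nitro group is deprotonated and the nitronate C=N bond is cleaved at −78 °C, so neither C2 nor C23 should epimerise), followed in the same flask by chemoselective borohydride reduction of the aldehyde, which is much faster than that of the α-branched cyclopentanone at this temperature.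

Step 3
Reactants: 5 (2R)-2-[(2R)-1-hydroxypropan-2-yl]cyclopentan-1-one
Product: 6 (2R)-2-[(2R)-1-(tert-butyldiphenylsilyloxy)propan-2-yl]cyclopentan-1-one
Conditions: t-BuPh2SiCl, imidazole, DMF, 0 °C → rt
Reagents that add atoms: tert-butyl(chloro)diphenylsilane, CC(C)(C)[Si](Cl)(c1ccccc1)c1ccccc1
Why: Silylation of the primary alcohol drains the hydroxy ketone/hemiketal equilibrium, and the tert-butyldiphenylsilyl ether is chosen because it must survive Mg/MeOH, RuO4 and CF3CO2H later.

Step 4
Reactants: 6 (2R)-2-[(2R)-1-(tert-butyldiphenylsilyloxy)propan-2-yl]cyclopentan-1-one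
Product: 7 (5R)-5-[(2R)-1-(tert-butyldiphenylsilyloxy)propan-2-yl]cyclopent-1-en-1-yl trifluoromethanesulfonate
Conditions: LiN(i-Pr)2 (1.1 equiv), THF, −78 °C (ketone added to base); PhNTf2, −78 → 0 °C
Reagents that add atoms: N-phenylbis(trifluoromethanesulfonimide), O=S(=O)(N(c1ccccc1)S(=O)(=O)C(F)(F)F)C(F)(F)F
Why: Kinetic enolisation with the hindered amide base removes a C20 proton and not the hindered C23–H, so O-triflation fixes the double bond at C19=C20 and leaves the C23 stereocentre untouched.

Step 5
Reactants: 7 enol triflate; 8 tert-butyl carbamate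
Product: 9 tert-butyl N-{(5R)-5-[(2R)-1-(tert-butyldiphenylsilyloxy)propan-2-yl]cyclopent-1-en-1-yl}carbamate
Conditions: Pd2(dba)3 (2.5 mol%), Xantphos (7.5 mol%), Cs2CO3, 1,4-dioxane, 50 °C
Reagents that add atoms: none
Why: Palladium-catalysed C–N coupling of an enol triflate with a primary carbamate (Buchwald–Hartwig-type amidation with a wide-bite-angle diphosphine) gives the secondary enecarbamate without moving the C19=C20 double bond.

Step 6
Reactants: 10 sodium benzenesulfinate; 11 1,3-dibromopropane
Product: 12 (3-bromopropylsulfonyl)benzene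
Conditions: 11 (3 equiv), DMF, 60 °C
Reagents that add atoms: none
Why: S-Alkylation of the sulfinate by one end of the excess dibromide (SN2) gives the C15–C17 unit with its activating sulfone already on C17.

Step 7
Reactants: 9 secondary enecarbamate; 12 (3-bromopropylsulfonyl)benzene
Product: 13 tert-butyl N-[3-(phenylsulfonyl)propyl]-N-{(5R)-5-[(2R)-1-(tert-butyldiphenylsilyloxy)propan-2-yl]cyclopent-1-en-1-yl}carbamate
Conditions: NaH (1.05 equiv), DMF, 0 °C; then 12, 0 °C → rt
Reagents that add atoms: none
Why: N-Alkylation of the sodium carbamate with a primary bromide (SN2) builds the N24–C15 bond; the sulfone is carried in saturated form here because a carbamate anion would add to a 2-sulfonyl alkene, and the α-sulfonyl carbanion so formed would close a cyclopropane onto the bromide.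

Step 8
Reactants: 13 saturated sulfone
Product: 16 tert-butyl N-[3-(phenylsulfonyl)but-3-en-1-yl]-N-{(5R)-5-[(2R)-1-(tert-butyldiphenylsilyloxy)propan-2-yl]cyclopent-1-en-1-yl}carbamate, via Mannich base 14 (not isolated), via trimethylammonium iodide 15 (not isolated)
Conditions: LiN(i-Pr)2 (1.1 equiv), THF, −78 °C; CH2=NMe2+ I−, −78 → 0 °C; then MeI, MeOH, rt; then aq. NaHCO3, CH2Cl2, rt
Reagents that add atoms: N,N-dimethylmethyleneiminium iodide (Eschenmoser's salt), C=[N+](C)C.[I-]
Why: α-Sulfonyl carbanion formation, Mannich aminomethylation, N-methylation and E1cB (Hofmann-type) loss of trimethylamine is the standard α-methylenation of a sulfone and installs C18 as the CH2 terminus of the acceptor only after the nitrogen is fully substituted.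

Step 9
Reactants: 16 enecarbamate with N-tethered 2-sulfonyl alkene
Product: 17 tert-butyl (1R,5S)-9-(phenylsulfonyl)-1-[(2R)-1-(tert-butyldiphenylsilyloxy)propan-2-yl]-6-azaspiro[4.5]decane-6-carboxylate (both epimers at the sulfone carbon C17)
Conditions: Fe(acac)3 (30 mol%), PhSiH3 (2.5 equiv), Na2HPO4 (1 equiv), EtOH/ethylene glycol 5:1, 0.02 M, 60 °C
Reagents that add atoms: none
Why: An iron hydride generated from Fe(acac)3 and PhSiH3 should hand a hydrogen atom to C20 of the electron-rich enecarbamate rather than to the electron-poor sulfonyl alkene, giving the nucleophilic tertiary α-carbamoyl radical at C19, which adds to the unsubstituted C18 terminus; the resulting α-sulfonyl radical is reduced by divalent iron and protonated by ethanol, which returns trivalent iron. The closest known reaction type is the iron-catalysed hydrogen-atom-transfer reductive coupling of donor olefins (N-vinyl carbamates among them) with acceptor olefins such as vinyl sulfones, run here intramolecularly as a Giese-type cyclisation. Ring B closes in the 6-endo-trig mode, because the 5-exo carbon C17 is fully substituted and bears the sulfone, so attack there is hindered and polarity-mismatched. The new stereocentre C19 is controlled by C23: the planar radical in ring A should bond to C18 on the face opposite the CH(CH3)CH2OSi branch, which gives C19 (S) with N24 cis to the branch; C17 is also formed but its configuration does not matter because the sulfone is removed in step 10. The step needs chemoselective hydrogen-atom transfer and facial control at C19; the first rests on the donor/acceptor polarity of the two olefins (helped by high dilution and the phosphate buffer, which protects the enecarbamate from solvolysis), the second on the adjacent C23 substituent.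

Step 10
Reactants: 17 spirocyclic sulfone
Product: 18 tert-butyl (1R,5S)-1-[(2R)-1-(tert-butyldiphenylsilyloxy)propan-2-yl]-6-azaspiro[4.5]decane-6-carboxylate
Conditions: Mg turnings (10 equiv), MeOH, 50 °C
Reagents that add atoms: none
Why: Single-electron reductive desulfonylation cleaves the C17–S bond of the secondary alkyl phenyl sulfone and merges both C17 epimers into one compound, while the carbamate and the silyl ether are inert.

Step 11
Reactants: 18 N-Boc spiro-piperidine
Product: 19 tert-butyl (1R,5S)-7-oxo-1-[(2R)-1-(tert-butyldiphenylsilyloxy)propan-2-yl]-6-azaspiro[4.5]decane-6-carboxylate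
Conditions: RuO2·xH2O (10 mol%), NaIO4 (4 equiv), EtOAc/H2O 1:1, rt, short reaction time
Reagents that add atoms: sodium periodate, [Na+].[O-]I(=O)(=O)=O (oxygen delivered through RuO4 formed in the flask)
Why: RuO4 oxidation of the methylene next to a carbamate nitrogen gives the N-acyl lactam, and it is regiospecific because C15 is the only α-CH2 (C19 is fully substituted).

Step 12
Reactants: 19 N-Boc lactam; 20 allylmagnesium bromide
Product: 21 tert-butyl N-{(1S,2R)-1-(4-oxohept-6-en-1-yl)-2-[(2R)-1-(tert-butyldiphenylsilyloxy)propan-2-yl]cyclopentyl}carbamate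
Conditions: CH2=CHCH2MgBr (1.2 equiv), THF, −78 °C; aq. NH4Cl at −78 °C
Reagents that add atoms: none
Why: A Grignard reagent adds once to the ring carbonyl of an N-alkoxycarbonyl lactam at low temperature and the adduct opens at N24–C15 to the carbamate-protected amino ketone, which places C14 and C13 (plus one carbon to be lost in the metathesis) on C15; the C18–C19 bond and the C19 stereocentre from step 9 are unaffected.

Step 13
Reactants: 21 keto carbamate
Product: 24 (1R,5S,7R)-7-allyl-1-[(2R)-1-(tert-butyldiphenylsilyloxy)propan-2-yl]-6-azaspiro[4.5]decane, via amino ketone 22 (not isolated), via cyclic imine 23 (not isolated)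
Conditions: CF3CO2H/CH2Cl2 1:4, 0 °C; concentrate; NaBH4, MeOH, −40 → 0 °C
Reagents that add atoms: none
Why: Acid removes the Boc group, the amine recloses ring B on the C15 ketone as the cyclic imine, and axial hydride delivery on the face of ring B that carries the small C20 methylene (away from the C23 branch) should set C15 (R) with the allyl group equatorial and cis to C23; reducing cold, directly after cyclisation, limits migration of the allyl double bond into conjugation.

Step 14
Reactants: 24 secondary amine; 25 methyl 2-(bromomethyl)prop-2-enoate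
Product: 26 methyl 2-{[(1R,5S,7R)-7-allyl-1-[(2R)-1-(tert-butyldiphenylsilyloxy)propan-2-yl]-6-azaspiro[4.5]decan-6-yl]methyl}prop-2-enoate
Conditions: K2CO3, MeCN, rt → 40 °C
Reagents that add atoms: none
Why: N-Alkylation of the hindered amine with a doubly activated allylic bromide (the SN2 and SN2′ paths give the same product) introduces C25, C12 and the ester carbon C11.

Step 15
Reactants: 26 amino diene
Product: 27 tricyclic amino ester (rings A, B and C; C12=C13; methyl ester at C11; C3–OSi(t-Bu)Ph2; C2 R, C15 R, C19 S, C23 R)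
Conditions: second-generation Grubbs catalyst (5 mol%), camphor-10-sulfonic acid (1.1 equiv), CH2Cl2, 40 °C; aq. NaHCO3 work-up
Reagents that add atoms: none
Why: Ring-closing olefin metathesis between the allyl group and the acrylate closes ring C with C12=C13 conjugated to the ester and releases ethene; the amine is kept as its ammonium salt so that it does not bind ruthenium.

Step 16
Reactants: 27 tricyclic silyl ether
Product: 28 tricyclic amino ester with free C3–OH
Conditions: Bu4NF, THF, rt
Reagents that add atoms: none
Why: Fluoride cleaves the silyl ether, and the methyl enoate and the tertiary amine are inert to it.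

Step 17
Reactants: 28 tricyclic alcohol
Product: 29 tricyclic amino ester with C3 aldehyde
Conditions: Dess–Martin periodinane, CH2Cl2, 0 °C → rt; used at once
Reagents that add atoms: none
Why: Dess–Martin oxidation gives the α-branched aldehyde under non-basic conditions, so C2 should keep its configuration.

Step 18
Reactants: 29 tricyclic aldehyde; 30 dimethyl (1-diazo-2-oxopropyl)phosphonate
Product: 31 tricyclic amino ester with terminal alkyne C3≡C4
Conditions: K2CO3, MeOH, 0 °C → rt
Reagents that add atoms: none
Why: Seyferth–Gilbert homologation with the Ohira–Bestmann reagent converts the aldehyde into the alkyne under mild carbonate conditions, and in methanol the methyl ester cannot be scrambled.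

Step 19
Reactants: 32 dihydro-2H-pyran-2,4(3H)-dione
Product: 33 4-chloro-5,6-dihydro-2H-pyran-2-one
Conditions: (COCl)2, DMF (cat.), CH2Cl2, 0 °C → rt
Reagents that add atoms: oxalyl chloride, ClC(=O)C(Cl)=O
Why: A cyclic 1,3-dicarbonyl compound reacts with the Vilsmeier-type reagent at its enol oxygen to give the vinylogous acid chloride, and the ring fixes the future C5 and C8 cis across C6=C7.

Step 20
Reactants: 33 4-chloro-5,6-dihydro-2H-pyran-2-one
Product: 35 (2E)-5-(tert-butyldimethylsilyloxy)-3-chloro-N-methoxy-N-methylpent-2-enamide, via hydroxy amide 34 (not isolated)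
Conditions: MeNH(OMe)·HCl, AlMe3, CH2Cl2, 0 °C; aq. potassium sodium tartrate; crude 34, t-BuMe2SiCl, imidazole, DMF, 0 °C
Reagents that add atoms: N,O-dimethylhydroxylamine hydrochloride, CNOC.Cl; tert-butyl(chloro)dimethylsilane, CC(C)(C)[Si](C)(C)Cl
Why: Aluminium amide aminolysis (Weinreb amide formation) opens the lactone at the acyl carbon with the double-bond geometry retained, and the freed primary alcohol is silylated at once so that it cannot relactonise.

Step 21
Reactants: 35 silyloxy Weinreb amide
Product: 36 (2E)-5-(tert-butyldimethylsilyloxy)-3-chloropent-2-enal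
Conditions: i-Bu2AlH (1.2 equiv), THF, −78 °C; aq. potassium sodium tartrate; used at once
Reagents that add atoms: none
Why: Reduction of a Weinreb amide with i-Bu2AlH stops at the aldehyde through the chelated tetrahedral intermediate and does not touch the vinyl chloride.

Step 22
Reactants: 31 tricyclic alkyne; 36 chloro enal
Product: 37 propargylic alcohol (C4–C5 bond formed; C5 S at this stage; C9–OSiMe2t-Bu; methyl ester)
Conditions: (R,R)-ProPhenol [2,6-bis{[(2R)-2-(hydroxydiphenylmethyl)pyrrolidin-1-yl]methyl}-4-methylphenol] (20 mol%), Me2Zn (3 equiv), Ph3P=O (40 mol%), toluene, 0 °C; 36 (2 equiv) added last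
Reagents that add atoms: none
Why: Catalytic asymmetric alkynylation of an α,β-unsaturated aldehyde by the alkynylzinc formed from Me2Zn under a dinuclear zinc–ProPhenol catalyst forms the C4–C5 bond and should set the carbinol by catalyst control (5S by the priority rules while C3≡C4 is an alkyne, the same spatial arrangement as 5R in the target).

Step 23
Reactants: 37 propargylic alcohol
Product: 39 seco acid (C11 CO2H; free C5–OH and C9–OH), via diol methyl ester 38 (not isolated)
Conditions: Bu4NF, THF, 0 °C → rt; then LiOH, H2O/MeOH, rt; brought to pH 7 with aq. HCl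
Reagents that add atoms: lithium hydroxide, [Li+].[OH-]
Why: Fluoride removes the primary silyl ether and hydroxide then saponifies the methyl ester in the same flask; the non-activated vinyl chloride and the carbinol are stable to both.

Step 24
Reactants: 39 seco acid
Product: 40 fifteen-membered macrolactone with C3≡C4 alkyne
Conditions: 2-methyl-6-nitrobenzoic anhydride (1.5 equiv), DMAP (6 equiv), CH2Cl2, 1 mM, rt, slow addition of 39
Reagents that add atoms: none
Why: Shiina macrolactonisation under high dilution acylates the primary C9 hydroxyl, while the secondary C5 hydroxyl cannot compete because its lactone would be an eleven-membered ring containing the linear C2–C3≡C4–C5 unit.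

Step 25
Reactants: 40 macrocyclic alkyne
Product: 41 target CNP0129639.4
Conditions: H2 (1 atm), Pd/CaCO3 poisoned with Pb(OAc)2, quinoline, EtOAc, rt, stopped after one equivalent of H2
Reagents that add atoms: none
Why: Lindlar semi-hydrogenation adds hydrogen syn to the alkyne and should give the cis C3=C4 olefin, the trisubstituted enoate and the vinyl chloride being reduced far more slowly on the poisoned catalyst.

**Compound list**

1 | cyclopentanone | O=C1CCCC1 | starting material
2 | (E)-1-nitroprop-1-ene | C/C=C/[N+](=O)[O-] | starting material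
3 | (2R)-2-[(2R)-1-nitropropan-2-yl]cyclopentan-1-one | O=C1CCC[C@@H]1[C@@H](C)C[N+](=O)[O-] | intermediate
4 | (2R)-2-[(1R)-2-oxocyclopentyl]propanal | O=C1CCC[C@@H]1[C@@H](C)C=O | intermediate (not isolated)
5 | (2R)-2-[(2R)-1-hydroxypropan-2-yl]cyclopentan-1-one | O=C1CCC[C@@H]1[C@@H](C)CO | intermediate
6 | (2R)-2-[(2R)-1-(tert-butyldiphenylsilyloxy)propan-2-yl]cyclopentan-1-one | O=C1CCC[C@@H]1[C@@H](C)CO[Si](c2ccccc2)(c3ccccc3)C(C)(C)C | intermediate
7 | (5R)-5-[(2R)-1-(tert-butyldiphenylsilyloxy)propan-2-yl]cyclopent-1-en-1-yl trifluoromethanesulfonate | FC(F)(F)S(=O)(=O)OC1=CCC[C@@H]1[C@@H](C)CO[Si](c2ccccc2)(c3ccccc3)C(C)(C)C | intermediate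
8 | tert-butyl carbamate | CC(C)(C)OC(N)=O | starting material
9 | tert-butyl N-{(5R)-5-[(2R)-1-(tert-butyldiphenylsilyloxy)propan-2-yl]cyclopent-1-en-1-yl}carbamate | CC(C)(C)OC(=O)NC1=CCC[C@@H]1[C@@H](C)CO[Si](c2ccccc2)(c3ccccc3)C(C)(C)C | intermediate
10 | sodium benzenesulfinate | [Na+].[O-]S(=O)c1ccccc1 | starting material
11 | 1,3-dibromopropane | BrCCCBr | starting material
12 | (3-bromopropylsulfonyl)benzene | BrCCCS(=O)(=O)c1ccccc1 | intermediate
13 | tert-butyl N-[3-(phenylsulfonyl)propyl]-N-{(5R)-5-[(2R)-1-(tert-butyldiphenylsilyloxy)propan-2-yl]cyclopent-1-en-1-yl}carbamate | CC(C)(C)OC(=O)N(CCCS(=O)(=O)c1ccccc1)C2=CCC[C@@H]2[C@@H](C)CO[Si](c3ccccc3)(c4ccccc4)C(C)(C)C | intermediate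
14 | Mannich base: the N-[4-(dimethylamino)-3-(phenylsulfonyl)butyl] analogue of 13 (both C17 epimers) | CC(C)(C)OC(=O)N(CCC(CN(C)C)S(=O)(=O)c1ccccc1)C2=CCC[C@@H]2[C@@H](C)CO[Si](c3ccccc3)(c4ccccc4)C(C)(C)C | intermediate (not isolated)
15 | trimethylammonium iodide of 14 | CC(C)(C)OC(=O)N(CCC(C[N+](C)(C)C)S(=O)(=O)c1ccccc1)C2=CCC[C@@H]2[C@@H](C)CO[Si](c3ccccc3)(c4ccccc4)C(C)(C)C.[I-] | intermediate (not isolated)
16 | tert-butyl N-[3-(phenylsulfonyl)but-3-en-1-yl]-N-{(5R)-5-[(2R)-1-(tert-butyldiphenylsilyloxy)propan-2-yl]cyclopent-1-en-1-yl}carbamate | CC(C)(C)OC(=O)N(CCC(=C)S(=O)(=O)c1ccccc1)C2=CCC[C@@H]2[C@@H](C)CO[Si](c3ccccc3)(c4ccccc4)C(C)(C)C | intermediate (key-step precursor)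
17 | tert-butyl (1R,5S)-9-(phenylsulfonyl)-1-[(2R)-1-(tert-butyldiphenylsilyloxy)propan-2-yl]-6-azaspiro[4.5]decane-6-carboxylate (both C17 epimers) | CC(C)(C)OC(=O)N1CCC(S(=O)(=O)c2ccccc2)C[C@]13CCC[C@@H]3[C@@H](C)CO[Si](c4ccccc4)(c5ccccc5)C(C)(C)C | intermediate (key-step product)
18 | tert-butyl (1R,5S)-1-[(2R)-1-(tert-butyldiphenylsilyloxy)propan-2-yl]-6-azaspiro[4.5]decane-6-carboxylate | CC(C)(C)OC(=O)N1CCCC[C@]12CCC[C@@H]2[C@@H](C)CO[Si](c3ccccc3)(c4ccccc4)C(C)(C)C | intermediate
19 | tert-butyl (1R,5S)-7-oxo-1-[(2R)-1-(tert-butyldiphenylsilyloxy)propan-2-yl]-6-azaspiro[4.5]decane-6-carboxylate | CC(C)(C)OC(=O)N1C(=O)CCC[C@]12CCC[C@@H]2[C@@H](C)CO[Si](c3ccccc3)(c4ccccc4)C(C)(C)C | intermediate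
20 | allylmagnesium bromide | C=CC[Mg]Br | starting material
21 | tert-butyl N-{(1S,2R)-1-(4-oxohept-6-en-1-yl)-2-[(2R)-1-(tert-butyldiphenylsilyloxy)propan-2-yl]cyclopentyl}carbamate | CC(C)(C)OC(=O)N[C@]1(CCCC(=O)CC=C)CCC[C@@H]1[C@@H](C)CO[Si](c2ccccc2)(c3ccccc3)C(C)(C)C | intermediate
22 | 1-{(1S,2R)-1-amino-2-[(2R)-1-(tert-butyldiphenylsilyloxy)propan-2-yl]cyclopentyl}hept-6-en-4-one | N[C@]1(CCCC(=O)CC=C)CCC[C@@H]1[C@@H](C)CO[Si](c2ccccc2)(c3ccccc3)C(C)(C)C | intermediate (not isolated)
23 | (1R,5S)-7-allyl-1-[(2R)-1-(tert-butyldiphenylsilyloxy)propan-2-yl]-6-azaspiro[4.5]dec-6-ene | C=CCC1=N[C@]2(CCC1)CCC[C@@H]2[C@@H](C)CO[Si](c3ccccc3)(c4ccccc4)C(C)(C)C | intermediate (not isolated)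
24 | (1R,5S,7R)-7-allyl-1-[(2R)-1-(tert-butyldiphenylsilyloxy)propan-2-yl]-6-azaspiro[4.5]decane | C=CC[C@H]1CCC[C@@]2(N1)CCC[C@@H]2[C@@H](C)CO[Si](c3ccccc3)(c4ccccc4)C(C)(C)C | intermediate
25 | methyl 2-(bromomethyl)prop-2-enoate | COC(=O)C(=C)CBr | starting material
26 | methyl 2-{[(1R,5S,7R)-7-allyl-1-[(2R)-1-(tert-butyldiphenylsilyloxy)propan-2-yl]-6-azaspiro[4.5]decan-6-yl]methyl}prop-2-enoate | COC(=O)C(=C)CN1[C@@H](CC=C)CCC[C@]12CCC[C@@H]2[C@@H](C)CO[Si](c3ccccc3)(c4ccccc4)C(C)(C)C | intermediate
27 | tricyclic amino ester, C3–OSi(t-Bu)Ph2 (C2 R, C15 R, C19 S, C23 R) | COC(=O)C1=CC[C@H]2CCC[C@]3(CCC[C@@H]3[C@@H](C)CO[Si](c4ccccc4)(c5ccccc5)C(C)(C)C)N2C1 | intermediate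
28 | tricyclic amino ester, C3–OH | COC(=O)C1=CC[C@H]2CCC[C@]3(CCC[C@@H]3[C@@H](C)CO)N2C1 | intermediate
29 | tricyclic amino ester, C3 aldehyde | COC(=O)C1=CC[C@H]2CCC[C@]3(CCC[C@@H]3[C@@H](C)C=O)N2C1 | intermediate
30 | dimethyl (1-diazo-2-oxopropyl)phosphonate | COP(=O)(OC)C(=[N+]=[N-])C(C)=O | starting material
31 | tricyclic amino ester, C3≡C4 terminal alkyne | COC(=O)C1=CC[C@H]2CCC[C@]3(CCC[C@@H]3[C@@H](C)C#C)N2C1 | intermediate
32 | dihydro-2H-pyran-2,4(3H)-dione | O=C1CCOC(=O)C1 | starting material
33 | 4-chloro-5,6-dihydro-2H-pyran-2-one | O=C1C=C(Cl)CCO1 | intermediate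
34 | (2E)-3-chloro-5-hydroxy-N-methoxy-N-methylpent-2-enamide | CON(C)C(=O)/C=C(/Cl)CCO | intermediate (not isolated)
35 | (2E)-5-(tert-butyldimethylsilyloxy)-3-chloro-N-methoxy-N-methylpent-2-enamide | CON(C)C(=O)/C=C(/Cl)CCO[Si](C)(C)C(C)(C)C | intermediate
36 | (2E)-5-(tert-butyldimethylsilyloxy)-3-chloropent-2-enal | O=C/C=C(/Cl)CCO[Si](C)(C)C(C)(C)C | intermediate
37 | propargylic alcohol (C5 S; C9–OSiMe2t-Bu; methyl ester) | COC(=O)C1=CC[C@H]2CCC[C@]3(CCC[C@@H]3[C@@H](C)C#C[C@@H](O)/C=C(/Cl)CCO[Si](C)(C)C(C)(C)C)N2C1 | intermediate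
38 | diol methyl ester | COC(=O)C1=CC[C@H]2CCC[C@]3(CCC[C@@H]3[C@@H](C)C#C[C@@H](O)/C=C(/Cl)CCO)N2C1 | intermediate (not isolated)
39 | seco acid | OC(=O)C1=CC[C@H]2CCC[C@]3(CCC[C@@H]3[C@@H](C)C#C[C@@H](O)/C=C(/Cl)CCO)N2C1 | intermediate
40 | macrolactone with C3≡C4 alkyne | C[C@H]1C#C[C@@H](O)/C=C(/Cl)CCOC(=O)C2=CC[C@H]3CCC[C@]4(CCC[C@H]14)N3C2 | intermediate
41 | CNP0129639.4 (2S,5R,15R,19S,23R; C3=C4 cis) | C[C@H]1/C=C\[C@@H](O)/C=C(/Cl)CCOC(=O)C2=CC[C@H]3CCC[C@]4(CCC[C@H]14)N3C2 | target

**Step count and risks**

Total: 25 steps. Longest linear sequence: 21 steps (steps 1–5, 7–18 and 22–25, from cyclopentanone).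

Most likely to fail:

1. Step 9. The hydrogen atom may go to the sulfonyl alkene instead of the enecarbamate (reduced acceptor, or closure of the α-sulfonyl radical onto C20), the α-carbamoyl radical may be oxidised to the N-acyliminium ion and captured by ethanol before it cyclises, or the facial preference at C19 may be small. Fallback: from 16, acid-catalysed Markovnikov addition of thiophenol to the enecarbamate (PhSH, catalytic camphor-10-sulfonic acid, CH2Cl2, 0 °C, under argon in the dark) should give the N,S-acetal F1. Bu3SnH and AIBN in refluxing benzene under slow addition then cleave the C19–S bond, so the same C19 radical is made by a tin chain process that does not involve the sulfonyl alkene in the initiation. 6-endo closure and hydrogen transfer from the stannane come back to the route at 17.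

2. Step 13. The allyl double bond may migrate into conjugation with the ketone or the iminium ion before reduction, and hydride delivery to C15 may not be fully face-selective.

3. Step 22. Conversion may be low with the valuable alkyne as the limiting partner, the chloro enal may isomerise about C6=C7 before it reacts, or facial selectivity may be insufficient. Fallback: from 31 and 35, the magnesium acetylide of 31 (i-PrMgCl·LiCl, THF, 0 °C) is acylated by Weinreb amide 35 to give the ynone F2. Midland reduction with (S)-Alpine-borane (B-isopinocampheyl-9-borabicyclo[3.3.1]nonane from (−)-α-pinene, neat, rt), in which the linear alkynyl group is the small substituent, should give the same carbinol and returns to the route at 37.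

Further compounds
F1 | step 9 | tert-butyl N-[3-(phenylsulfonyl)but-3-en-1-yl]-N-{(2R)-1-(phenylsulfanyl)-2-[(2R)-1-(tert-butyldiphenylsilyloxy)propan-2-yl]cyclopentyl}carbamate (both C19 epimers) | CC(C)(C)OC(=O)N(CCC(=C)S(=O)(=O)c1ccccc1)C2(Sc3ccccc3)CCC[C@@H]2[C@@H](C)CO[Si](c4ccccc4)(c5ccccc5)C(C)(C)C
F2 | step 22 | ynone (C5 ketone between C3≡C4 and C6=C7; C9–OSiMe2t-Bu; methyl ester) | COC(=O)C1=CC[C@H]2CCC[C@]3(CCC[C@@H]3[C@@H](C)C#CC(=O)/C=C(/Cl)CCO[Si](C)(C)C(C)(C)C)N2C1
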